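Numbering (p-menthane) of the central cyclohexane: C1 = C(CH3)–O, C3 = CH bound to C3 of quinolinone A, C4 = CH bearing C8 (CMe2–O), C5 = CH bound to C3 of quinolinone B. Ring A is the pyran O–C8–C4–C3 fused trans on C3–C4, and ring B is the pyran O–C1–C6–C5 bridging C1 and C5.
Cuts: O–C8 (ring A) and O–C1 (ring B) first, then C1–CH3, last the two bonds C3–quinolinone A and C5–quinolinone B.
Enabling feature: C3 and C5 are both β to C1 and flank C4. They are therefore the two β-carbons of a cyclohexa-2,5-dienone whose carbonyl carbon is C1 and whose quinol carbon C4 already carries C8, and each accepts the nucleophilic C3 of one 4-hydroxy-1-methylquinolin-2-one.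
Forward: dearomatise 4-isopropylphenol, attach both quinolinones in one operation, add CH3 to C1. One acid treatment then closes ring B and, once the positive charge has moved from C4 to C8, ring A.
Stereochemistry: C3 and C5 come from a chiral primary amine catalyst (trans, same sense, so C4 is not yet stereogenic). C1 is fixed by the reach of the axial quinolinone B, and C4 by thermodynamic control (C8 equatorial, ring A trans-diequatorial).

Key step: step 2

Assumption: the sense of induction of the cinchona primary amine on the quinol dienone cannot be known in advance; the pseudoenantiomer that gives the (3R,5R) series is chosen by trial.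

Step 1
Reactants: 1 4-isopropylphenol
Product: 2 4-hydroxy-4-(propan-2-yl)cyclohexa-2,5-dien-1-one
Conditions: PhI(OAc)2 (1.1 equiv), MeCN/H2O 3:1, 0 °C to rt
Reagents that add atoms: water, O
Why: Oxidative dearomatisation of a 4-alkylphenol with a trivalent iodine reagent, in which the phenol oxygen binds to iodine, iodobenzene leaves and water traps the electron-poor ring at the substituted para carbon, a standard entry to p-quinols; 2 has a mirror plane and no stereocentre.

Step 2
Reactants: 2 4-hydroxy-4-(propan-2-yl)cyclohexa-2,5-dien-1-one; 3 4-hydroxy-1-methylquinolin-2(1H)-one (2.4 equiv)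
Product: 5 (3R,5R)-4-hydroxy-3,5-bis(4-hydroxy-1-methyl-2-oxo-1,2-dihydroquinolin-3-yl)-4-(propan-2-yl)cyclohexan-1-one, via mono-adduct enone 4 (not isolated)
Conditions: 9-amino-9-deoxy-epi-quinine or 9-amino-9-deoxy-epi-quinidine (20 mol %, whichever gives the (3R,5R) product), CF3CO2H (40 mol %), THF, 40 °C
Reagents that add atoms: none
Why: Proposed new method: the primary amine condenses with the carbonyl group of 2 to a cross-conjugated iminium ion, the vinylogous acid 3 attacks one β-carbon through its C3, hydrolysis releases enone 4, and 4 re-enters the same cycle through its remaining enone arm, so that both quinolinone C3–CH bonds arise under one catalyst. The closest known reaction types are the cinchona primary amine catalysed Michael addition of 4-hydroxycoumarins and 4-hydroxyquinolin-2-ones to cyclic enones, the amine-catalysed desymmetrising addition of malonates to 4,4-disubstituted cyclohexa-2,5-dienones, and the ligand-controlled sequential double addition of dialkylzincs to such dienones under copper catalysis; what is new is the double addition of this nucleophile. No ring is closed in this step. The first benzylic centre is set by the catalyst, which picks one of the two enantiotopic arms and meets it on the face of the small hydroxyl group, away from isopropyl. The second centre is set by the same enantioface preference, which on the other arm points to the opposite ring face, and the substrate helps because axial attack on the half-chair of 4 that holds quinolinone and isopropyl equatorial comes in trans to the 5-substituent, the usual outcome with 5-substituted cyclohexenones. The step needs C- over O-alkylation (O-attack is reversible and the C–C adduct is the sink), survival of the acid-labile quinol (the ammonium salt buffer is too weak to ionise it) and trans over cis selectivity, and any minor enantiomer of 4 is steered by the catalyst into the achiral cis isomer, which is removed by chromatography and so should raise the enantiopurity of 5, whose C4 is no stereocentre because its two branches are alike.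

Step 3
Reactants: 5 (3R,5R)-4-hydroxy-3,5-bis(4-hydroxy-1-methyl-2-oxo-1,2-dihydroquinolin-3-yl)-4-(propan-2-yl)cyclohexan-1-one
Product: 6 (3R,5R)-3,5-bis(4-hydroxy-1-methyl-2-oxo-1,2-dihydroquinolin-3-yl)-1-methyl-4-(propan-2-yl)cyclohexane-1,4-diol (p-menthane numbering; 1-OH cis to the C5 quinolinone and to isopropyl; 1-OH trans to 4-OH)
Conditions: MeMgBr (6 equiv), LaCl3·2LiCl (1 equiv), THF, 0 °C to rt; aq NH4Cl
Reagents that add atoms: methylmagnesium bromide, C[Mg]Br
Why: Lanthanide-promoted Grignard 1,2-addition to a ketone, in which three equivalents are consumed by the acidic OH groups, whose anions keep the ketone open, make the quinolinone carbonyls inert and disfavour retro-Michael cleavage, LaCl3·2LiCl curbs enolisation, and attack from the equatorial side, opposite the axial C5 quinolinone, should place the new hydroxyl axial and cis to that quinolinone, a configuration of no consequence because C1 is ionised in step 4.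

Step 4
Reactants: 6 (3R,5R)-3,5-bis(4-hydroxy-1-methyl-2-oxo-1,2-dihydroquinolin-3-yl)-1-methyl-4-(propan-2-yl)cyclohexane-1,4-diol
Product: 8 CNP0229685.8 with (1R,3S,4R,5S) configuration in p-menthane numbering, via ring-B ether 7 (not isolated)
Conditions: CF3SO3H (3 equiv), CH2Cl2, 0 °C to rt
Reagents that add atoms: none
Why: Brønsted-acid dehydrative cycloetherification through tertiary p-menthyl cations, the closures known from o-hydroxyaryl menthenes of the cannabidiol type and from 3-prenyl-4-hydroxyquinolin-2-ones: the C1 cation is within reach only of the oxygen of the axial C5 quinolinone and only on that face, which sets C1, gives 7 and turns C5 into a bridgehead that can neither lose nor shift its hydrogen, after which the C4 cation passes into the C8 cation by a Wagner–Meerwein 1,2-hydride shift (the terpinen-4-yl to p-menth-8-yl change) and is trapped by the oxygen of the C3 quinolinone, and since every C–O ionisation and the shift are reversible in this medium C4 should settle under thermodynamic control with H axial, C8 equatorial and ring A trans-diequatorially fused (the C3 and C5 descriptors change from R to S only because C4 loses its oxygen).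

Compound list
1 | 4-isopropylphenol | CC(C)c1ccc(O)cc1 | starting material
2 | 4-hydroxy-4-(propan-2-yl)cyclohexa-2,5-dien-1-one | CC(C)C1(O)C=CC(=O)C=C1 | intermediate
3 | 4-hydroxy-1-methylquinolin-2(1H)-one | Cn1c(=O)cc(O)c2ccccc21 | starting material
4 | (4R,5R)-4-hydroxy-5-(4-hydroxy-1-methyl-2-oxo-1,2-dihydroquinolin-3-yl)-4-(propan-2-yl)cyclohex-2-en-1-one (quinolinone cis to OH) | CC(C)[C@@]1(O)C=CC(=O)C[C@@H]1c1c(O)c2ccccc2n(C)c1=O | intermediate
5 | (3R,5R)-4-hydroxy-3,5-bis(4-hydroxy-1-methyl-2-oxo-1,2-dihydroquinolin-3-yl)-4-(propan-2-yl)cyclohexan-1-one (quinolinones trans, C4 not stereogenic) | CC(C)C1(O)[C@@H](c2c(O)c3ccccc3n(C)c2=O)CC(=O)C[C@@H]1c1c(O)c2ccccc2n(C)c1=O | intermediate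
6 | (3R,5R)-3,5-bis(4-hydroxy-1-methyl-2-oxo-1,2-dihydroquinolin-3-yl)-1-methyl-4-(propan-2-yl)cyclohexane-1,4-diol, 1-OH cis to the C5 quinolinone and trans to 4-OH (the C1 epimer would serve equally) | CC(C)[C@]1(O)[C@@H](c2c(O)c3ccccc3n(C)c2=O)C[C@](C)(O)C[C@@H]1c1c(O)c2ccccc2n(C)c1=O | intermediate
7 | ring-B ether: oxygen of the C5 quinolinone bonded to C1 on the face of that quinolinone (2-oxabicyclo[3.3.1]nonane), C4 still with axial OH and equatorial isopropyl, C3 quinolinone free and equatorial | CC(C)[C@]1(O)[C@@H](c2c(O)c3ccccc3n(C)c2=O)C[C@@]2(C)C[C@@H]1c1c(c3ccccc3n(C)c1=O)O2 | intermediate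
8 | CNP0229685.8, (1R,3S,4R,5S) in p-menthane numbering: 2,2,6-trimethyl-dihydropyrano[3,2-c]quinolin-5-one (ring A) trans-fused on C3–C4, second 6-methylpyrano[3,2-c]quinolin-5-one (ring B) bridging C1 and C5, C1–CH3 trans to the ring-B oxygen | Cn1c(=O)c2c(c3ccccc31)OC(C)(C)[C@@H]1[C@@H]2C[C@@]2(C)C[C@@H]1c1c(c3ccccc3n(C)c1=O)O2 | target

Total steps: 4. Longest linear sequence: 4 steps (1 → 2 → 5 → 6 → 8).

Steps most likely to fail

Step 2.
- What may go wrong: the reaction may stall after the first addition beside the quaternary carbon. Facial selectivity in the second addition may be poor if the isopropyl group outweighs the catalyst. The mono-adduct may be lost by dehydrative aromatisation.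
- Fallback: the vinylogous acid/iminium pair is replaced by an aryl–rhodium nucleophile (Hayashi–Miyaura conjugate addition). This is an irreversible carbometalation under strong ligand control, known for cyclic enones and cyclohexadienones.
- Course: it sets out from 3. O-Benzylation (BnBr, K2CO3, DMF) gives 4-(benzyloxy)-1-methylquinolin-2(1H)-one F1. Bromination (NBS, MeCN) gives 4-(benzyloxy)-3-bromo-1-methylquinolin-2(1H)-one F2. Miyaura borylation (B2pin2, PdCl2(dppf), KOAc, dioxane, 80 °C) gives 4-(benzyloxy)-1-methyl-3-(4,4,5,5-tetramethyl-1,3,2-dioxaborolan-2-yl)quinolin-2(1H)-one F3.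
- Addition: the boronate (3 equiv) is added to 2 with [RhCl(C2H4)2]2/(R)-BINAP, aq KOH, dioxane, 50 °C. (R)-BINAP is the ligand enantiomer that gives the (R)-3-aryl sense on cyclohex-2-enone. The reaction passes through the mono-arylated enone F4 to the bis(benzyl ether) of 5 F5.
- Return: hydrogenolysis (H2, Pd/C, EtOAc) comes back to the route at 5.

Step 4.
- What may go wrong: oxygen may trap the ring cation at C4 before the hydride has moved. Hydride may migrate from the benzylic C3–H, with loss of configuration. The wrong quinolinone may close ring A.
- Fallback: the cationic 1,2-shift is replaced by a syn-elimination followed by Markovnikov hydroalkoxylation of a defined prenyl-type alkene.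
- Course: it sets out from 6, which is exposed only to camphorsulfonic acid (10 mol %) in CH2Cl2 at 0 °C so that the reaction halts at 7, now isolated. Ac2O/pyridine masks the free vinylogous acid as the acetate of 7 F6.
- Elimination: methyl N-(triethylammoniosulfonyl)carbamate (Burgess reagent, toluene, 70 °C) removes the C4 hydroxyl by syn-elimination. Only the freely rotating isopropyl C–H qualifies, because C3–H is anti to the axial C–O bond and loss of C5–H would create a bridgehead alkene. This gives the isopropylidene acetate F7.
- Return: HCl in MeOH cleaves the acetate to the isopropylidene hydroxyquinolinone F8. It is protonated at C4 from the axial face opposite quinolinone B and cyclises in the same flask as 3-prenyl-4-hydroxyquinolin-2-ones do, rejoining the route at 8.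

Step 3.
- What may go wrong: the threefold magnesium salt may precipitate, the ketone may enolise instead of adding, and retro-Michael cleavage may occur on prolonged exposure to base.
- Fallback: carbonyl olefination takes the place of carbanion addition.
- Course: it sets out from 5. A Wittig reaction with excess Ph3P=CH2 (from Ph3PCH3Br and KOtBu, THF/DMSO, in which the polyanion stays dissolved and enolisation is merely reversible) gives the exocyclic methylene analogue of 5 F9.
- Return: under the conditions of step 4 the 1,1-disubstituted alkene is protonated in the Markovnikov sense to the same C1 cation that 6 gives, so the route is rejoined at 7.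

Further compounds
F1 | step 2 | 4-(benzyloxy)-1-methylquinolin-2(1H)-one | Cn1c(=O)cc(OCc2ccccc2)c2ccccc21
F2 | step 2 | 4-(benzyloxy)-3-bromo-1-methylquinolin-2(1H)-one | Cn1c(=O)c(Br)c(OCc2ccccc2)c2ccccc21
F3 | step 2 | 4-(benzyloxy)-1-methyl-3-(4,4,5,5-tetramethyl-1,3,2-dioxaborolan-2-yl)quinolin-2(1H)-one | Cn1c(=O)c(B2OC(C)(C)C(C)(C)O2)c(OCc2ccccc2)c2ccccc21
F4 | step 2 | (4R,5R)-5-[4-(benzyloxy)-1-methyl-2-oxo-1,2-dihydroquinolin-3-yl]-4-hydroxy-4-(propan-2-yl)cyclohex-2-en-1-one | CC(C)[C@@]1(O)C=CC(=O)C[C@@H]1c1c(OCc2ccccc2)c2ccccc2n(C)c1=O
F5 | step 2 | (3R,5R)-3,5-bis[4-(benzyloxy)-1-methyl-2-oxo-1,2-dihydroquinolin-3-yl]-4-hydroxy-4-(propan-2-yl)cyclohexan-1-one | CC(C)C1(O)[C@@H](c2c(OCc3ccccc3)c3ccccc3n(C)c2=O)CC(=O)C[C@@H]1c1c(OCc2ccccc2)c2ccccc2n(C)c1=O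
F6 | step 4 | acetate of 7 (4-acetoxy group on the C3 quinolinone) | CC(C)[C@]1(O)[C@@H](c2c(OC(C)=O)c3ccccc3n(C)c2=O)C[C@@]2(C)C[C@@H]1c1c(c3ccccc3n(C)c1=O)O2
F7 | step 4 | isopropylidene acetate (C4=C8 alkene, ring B closed, C3 quinolinone as 4-acetate) | CC(C)=C1[C@@H](c2c(OC(C)=O)c3ccccc3n(C)c2=O)C[C@@]2(C)C[C@@H]1c1c(c3ccccc3n(C)c1=O)O2
F8 | step 4 | isopropylidene hydroxyquinolinone (C4=C8 alkene, ring B closed, C3 quinolinone free) | CC(C)=C1[C@@H](c2c(O)c3ccccc3n(C)c2=O)C[C@@]2(C)C[C@@H]1c1c(c3ccccc3n(C)c1=O)O2
F9 | step 3 | exocyclic methylene analogue of 5 (C1=CH2 in place of C1=O, 3R,5R) | CC(C)C1(O)[C@@H](c2c(O)c3ccccc3n(C)c2=O)CC(=C)C[C@@H]1c1c(O)c2ccccc2n(C)c1=O
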